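The numbers in the tables were computed for an exercise; noise was put on by code.

I had no constants for this flask, so for a quick number I took what your two runs could give directly.

| flask | starting material | coupling partner | capture agent | free catalyst | remark | time |
|---|---|---|---|---|---|---|
| summer | 0.10 M | 0.12 M | 0.030 M | 5.4 mM | the very flask that is asked about, followed so far |  |
| dawn | 0.15 M | 0.12 M | 0.030 M | 5.4 mM | run made earlier |  |
| flask | 0.10 M | 0.120 M | 0.0300 M | 5.4 mM |  | 8.0 d |

| run | time / h | target / % | starting material / % |
|---|---|---|---|
| summer | 25.0 | 37.3 | 62.4 |
| summer | 50.0 | 41.0 | 57.8 |
| summer | 72.0 | 42.3 | 58.4 |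
| summer | 96.0 | 41.9 | 58.8 |
| summer | 120 | 41.1 | 57.6 |
| dawn | 1.50 | 3.7 | 96.0 |
| dawn | 3.00 | 6.6 | 91.9 |
| dawn | 6.00 | 12.0 | 87.3 |
| dawn | 10.0 | 17.7 | 82.3 |
| dawn | 20.0 | 23.8 | 76.1 |

(scatter of a reading: 0.5 percentage points)

- removed target is counted in
- additions bring no volume worth counting

- north-west: change nothing and wait 2.5 d more
- north-east: at 8.0 d add coupling partner, 50.0% of the amount charged, then wait 2.5 d
- south-east: at 8.0 d take out 90% of the target then present, then wait 2.5 d
- west: at 8.0 d add free catalyst, 100% of the amount charged, then wait 2.5 d

1. target, in percent of the starting material first charged, at 8.0 d
2. the remedy with the largest gain of target, or "none" below 2 percentage points (north-west / north-east / south-east / west / none)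
3. target present, with what was taken out counted in, in percent of the starting material first charged, after south-east
4. target present, with what was taken out counted in, in percent of the starting material first charged, after west

The summer run, which is the asked flask followed so far, levelled at 41.6% of its starting material, with 57.6% of that charge still present at the last reading. Free catalyst was charged at 5.40% of the starting material, so the summer run had made 7.70 target per catalyst charged, the total turnover number. The dawn run had reached 6.61 per catalyst by its last reading, less than that count, so it did not contradict it.

I read the stop as loss of working catalyst, so I expected waiting, more coupling partner and removing target to bring nothing. A second dose equal to the first should buy the same count again. The starting material left was more than that dose needed, and the summer run had levelled by 50.0 h, a shorter time than the 2.5 d of waiting. So I put 41.6% for now and for south-east, and 83.2% after west.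

Your forecast gave 41.5%, west, 41.7% and 50%, on the ground that “Fresh catalyst should restart turnover until it too is titrated”. We parted on the size of west, where my figure stood higher.

The flask gave 41.9% at 8.0 d, west as best, 41.9% after south-east and 89.3% after west, above my figure and yours.

    released group → by-product carried off (k = 0.152 h⁻¹)
    catalyst intermediate A + capture agent → trapped intermediate (k = 12.3 M⁻¹ h⁻¹)
    catalyst intermediate E ⇌ free catalyst + target (K = 3.64 M, k = 8.10 h⁻¹)
    catalyst intermediate D ⇌ catalyst intermediate E (K = 0.677, k = 444 h⁻¹)
    catalyst intermediate B ⇌ released group + catalyst intermediate C (K = 9.80 M, k = 7.64 h⁻¹)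
    coupling partner + free catalyst ⇌ catalyst intermediate A (K = 21.4 M⁻¹, k = 82.9 M⁻¹ h⁻¹)
    starting material + catalyst intermediate C → catalyst intermediate D (k = 103 M⁻¹ h⁻¹)
    catalyst intermediate A ⇌ catalyst intermediate B (K = 0.444, k = 11.1 h⁻¹)

In the flask, the fresh dose made 8.78 target per catalyst against the 7.70 I had carried. The main reason for the stop was the falling back of catalyst intermediate B to catalyst intermediate A: in the run without that step, the flask reached 100% at 8.0 d instead of 41.9%. Each return exposes catalyst intermediate A to the capture agent again, and at 192 h the flask held >99.9% of its catalyst as trapped intermediate, with 82% of the capture agent left. In a neighbour flask with less catalyst, free catalyst charged at 1.40% of the starting material gave 10.8% by the carried count, and that flask stood at 10.1%.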